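(The readings come from a simulation with constants of no real substance; scatter was added.)

Amounts first: Saturday's flask and Tuesday's run hold the same substrate, coupling partner and free catalyst, and differ in capture agent, 3.1 mM against 4.7 mM.

| flask | substrate | coupling partner | capture agent | free catalyst | remark |
|---|---|---|---|---|---|
| Saturday's | 31 mM | 1.1 equiv | 3.1 mM | 1 mol% | the very flask that is asked about, followed so far |
| Tuesday's | 31 mM | 1.1 equiv | 4.7 mM | 1 mol% | run made earlier |
| flask | 31 mM | 1.10 equiv | 3.10 mM | 1 mol% |  |

- Saturday's (time / s: product / %, substrate / %): 12.0: 1.0, 97.4; 25.0: 3.4, 95.3; 40.0: 1.7, 95.6; 50.0: 5.2, 93.5; 60.0: 6.3, 94.1; 80.0: 5.2, 96.2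
- Tuesday's (time / min: product / %, substrate / %): 0.500: 1.1, 98.4; 0.833: 4.7, 94.6; 1.33: 4.8, 91.8; 2.00: 6.4, 93.6; 4.00: 8.9, 88.9; 6.00: 11.4, 90.2

(standard deviation of a reading: 1 percentage point)

- no earlier run changes the charge of free catalyst; that part of a forecast is a guess

* apparent order in free catalyst when 10% of the substrate are converted (percent change of the rate of making product for one percent more free catalyst charged)

Does the capture agent change the start? Not that I can read: at 50.0 s Saturday's run shows 5.2% of product and Tuesday's run 4.7%, a gap inside a scatter of 1 percentage point on each reading.

Then why does Tuesday's run bend? Its mean rate is 0.0320 min⁻¹ of the substrate charged up to 2.00 min and 0.0125 min⁻¹ from there to 6.00 min, while the mean product in those stretches goes from 3.20% to 8.90%. I take it that catalyst is lost at a fixed chance for each product made, so that the rate falls in a straight line with product, and this line reaches zero at a reading of 12.6%.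

And for Saturday's flask? I assume that the chance of loss goes with the capture agent, so scaling by the two charges gives an estimate of 19.0%, which carries the scatter of the readings: this is its ceiling, the fraction of the substrate charged that turns to product before the catalyst is gone, which is the turnover number times the loading.

Why should the order leave one? At 10% conversion Saturday's flask keeps, by my estimate, a live share of 47.5%, the conversion taken over the ceiling and subtracted from the whole. On this picture, a guess since no earlier run changes the charge of free catalyst, one percent more catalyst raises both the starting rate and the ceiling by one percent, which makes the order the reciprocal of the live share, 2.11 by my reckoning.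

The forecast gives 1.3, “I lean slightly above one”, and my figure stands higher. The flask gives 2.4.

    substrate + catalyst intermediate B ⇌ idle complex, settled at all times (K = 86.0 M⁻¹)
    substrate + catalyst intermediate A → catalyst intermediate B (k = 21.0 M⁻¹ s⁻¹)
    catalyst intermediate B → free catalyst + product (k = 0.400 s⁻¹)
    coupling partner + free catalyst → catalyst intermediate A (k = 670 M⁻¹ s⁻¹)
    catalyst intermediate A + capture agent → trapped intermediate (k = 12.0 M⁻¹ s⁻¹)

At the charged amounts of Saturday's flask, catalyst intermediate A has a half-life of 1.06 s against substrate and 18.6 s against capture agent, longer by a factor of 17.5, which means about one passage in that many ends as trapped intermediate, and that count of passages times the loading is what the ceiling, 19.0% in my estimate, stands for. Saturday's flask holds 16.8% of product at 60.0 min, with trapped intermediate at >99.9% of the catalyst charged.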